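**Retrosynthetic overview**
1. Target ⇐ C9‑O‑TES ether 30 ⇐ ring‑closing metathesis at C4=C5 of seco‑diene 29; the ten‑membered carbocycle is closed last.
2. 29 ⇐ three fragments of similar size joined late: zinc Barbier allylation (C7–C8) of bromobutenolide 23 with aldehyde 16, then Mitsunobu esterification (inversion at C8) with epoxy acid 26.
3. 16 ⇐ aldol/dehydration (C1=C10) of β‑silyloxy ester 10 (from (R)‑glycidol) with cis‑epoxy aldehyde 6 (Sharpless epoxidation of a Z‑dienol).
4. 23 ⇐ metathesis of the 2‑(bromomethyl)acrylate of (S)‑hexa‑1,4‑dien‑3‑ol (Sharpless kinetic resolution); 26 ⇐ Sharpless epoxidation of tiglyl alcohol, then oxidation.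
5. Ring order: C2–C3 oxirane → butenolide/methylene lactone → side‑chain oxirane (made separately) → carbocycle.

Assumption: atom labels follow germacrane numbering (C6 lactone O‑carbon, C7 ring fusion, C8 acyloxy, C9 carbinol, C10 bears CO2Me = C14, C2/C3 ring oxirane, C4 bears Me = C15, C11–C13 methylene lactone); CH2O, CO, MeOH and protecting‑group chlorides are treated as reagents, and all numbered starting materials are taken as catalogue compounds.

**Step 1**
Reactants: 1 2-methylbut-1-en-3-yne
Product: 3 4-methylpent-4-en-2-yn-1-ol, via lithium acetylide 2 (not isolated)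
Conditions: n-BuLi, THF, −78 °C; (CH2O)n, −78 → 20 °C; H2O
Reagents that add atoms: formaldehyde (as paraformaldehyde) C=O; n-butyllithium [Li]CCCC (lithium is held only in 2)
Why: Deprotonation of the terminal alkyne and 1,2-addition of the acetylide to formaldehyde (acetylide hydroxymethylation); no stereocentre is formed.

**Step 2**
Reactants: 3 4-methylpent-4-en-2-yn-1-ol
Product: 4 (2Z)-4-methylpenta-2,4-dien-1-ol
Conditions: H2 (1 atm, stopped at 1.0 equiv), Pd/CaCO3 poisoned with Pb(OAc)2, quinoline, EtOAc, 0 °C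
Reagents that add atoms: none
Why: Lindlar semihydrogenation delivers H2 syn to the alkyne and gives the Z alkene, while the 1,1-disubstituted alkene survives when uptake is stopped at one equivalent.

**Step 3**
Reactants: 4 (2Z)-4-methylpenta-2,4-dien-1-ol
Product: 5 [(2S,3R)-3-(prop-1-en-2-yl)oxiran-2-yl]methanol
Conditions: Ti(OiPr)4 (10 mol %), L-(+)-diethyl tartrate (12 mol %), t-BuOOH, 4 Å MS, CH2Cl2, −20 °C
Reagents that add atoms: tert-butyl hydroperoxide CC(C)(C)OO
Why: Sharpless asymmetric epoxidation oxidises only the allylic-alcohol double bond; L-(+)-tartrate sets the carbinol-bearing oxirane carbon S and the Z geometry makes the epoxide cis, hence (2S,3R), which becomes C2/C3 of the target (Z substrates typically give about 85–90 % ee, and the minor enantiomer is removed as a diastereomer after step 9).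

**Step 4**
Reactants: 5 [(2S,3R)-3-(prop-1-en-2-yl)oxiran-2-yl]methanol
Product: 6 (2R,3R)-3-(prop-1-en-2-yl)oxirane-2-carbaldehyde
Conditions: Dess–Martin periodinane, NaHCO3, CH2Cl2, 0 °C; used at once
Reagents that add atoms: none
Why: Buffered Dess–Martin oxidation gives the cis α,β-epoxy aldehyde without epimerisation (the C2 descriptor changes to R by priority only).

**Step 5**
Reactants: 7 (R)-glycidol
Product: 8 (2S)-2-{[(4-methoxyphenyl)methoxy]methyl}oxirane
Conditions: NaH, 4-methoxybenzyl chloride, Bu4NI (cat.), THF/DMF, 0 → 20 °C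
Reagents that add atoms: 4-methoxybenzyl chloride COc1ccc(CCl)cc1
Why: Williamson etherification of the primary alkoxide leaves the stereocentre (future C9) untouched (the descriptor changes to S by priority only).

**Step 6**
Reactants: 8 (2S)-2-{[(4-methoxyphenyl)methoxy]methyl}oxirane
Product: 9 methyl (3S)-3-hydroxy-4-[(4-methoxyphenyl)methoxy]butanoate
Conditions: CO (40 atm), Co2(CO)8 (5 mol %), 3-hydroxypyridine (10 mol %), MeOH/THF, 60 °C
Reagents that add atoms: carbon monoxide [C-]#[O+]; methanol CO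
Why: Cobalt-catalysed ring-opening carbomethoxylation of a terminal epoxide: [Co(CO)4]− attacks the CH2 carbon, then CO insertion and methanolysis give the β-hydroxy ester with the secondary C–O bond (C9) retained.

**Step 7**
Reactants: 9 methyl (3S)-3-hydroxy-4-[(4-methoxyphenyl)methoxy]butanoate
Product: 10 methyl (3S)-4-[(4-methoxyphenyl)methoxy]-3-(triethylsilyloxy)butanoate
Conditions: Et3SiCl, imidazole, CH2Cl2, 0 °C
Reagents that add atoms: chlorotriethylsilane CC[Si](CC)(CC)Cl
Why: Standard silylation gives a small, non-chelating ether at C9 that later directs Felkin–Anh addition and is removed under mild conditions.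

**Step 8**
Reactants: 10 methyl (3S)-4-[(4-methoxyphenyl)methoxy]-3-(triethylsilyloxy)butanoate; 6 (2R,3R)-3-(prop-1-en-2-yl)oxirane-2-carbaldehyde
Product: 12 methyl (3S)-2-{hydroxy[(2S,3R)-3-(prop-1-en-2-yl)oxiran-2-yl]methyl}-4-[(4-methoxyphenyl)methoxy]-3-(triethylsilyloxy)butanoate (diastereomer mixture at the two new centres), via lithium enolate 11 (not isolated)
Conditions: LiN(iPr)2, THF, −78 °C, 30 min; then 6, −78 °C; AcOH quench at −78 °C
Reagents that add atoms: lithium diisopropylamide CC(C)N([Li])C(C)C (lithium is held only in 11)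
Why: Lithium ester-enolate aldol addition forms the C1–C10 bond at −78 °C, where β-elimination of the silyloxy group is slow; the two new stereocentres are erased in step 9.

**Step 9**
Reactants: 12 aldol adduct (diastereomer mixture)
Product: 14 methyl (2E)-2-[(1S)-2-[(4-methoxyphenyl)methoxy]-1-(triethylsilyloxy)ethyl]-3-[(2S,3R)-3-(prop-1-en-2-yl)oxiran-2-yl]prop-2-enoate, via mesylate 13 (not isolated)
Conditions: MsCl, Et3N, CH2Cl2, 0 °C; then DBU, 0 → 20 °C
Reagents that add atoms: methanesulfonyl chloride CS(=O)(=O)Cl (the sulfonyl group is held only in 13)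
Why: Mesylation and E1cB elimination through the ester-stabilised carbanion expel mesylate in preference to the silyloxy group and give the thermodynamically preferred (E)-alkylidene ester with the oxiranyl group trans to CO2Me (C1=C10 of the target); any Z isomer and the epoxide-derived minor diastereomer are removed by chromatography.

**Step 10**
Reactants: 14 PMB ether
Product: 15 methyl (2E)-2-[(1S)-2-hydroxy-1-(triethylsilyloxy)ethyl]-3-[(2S,3R)-3-(prop-1-en-2-yl)oxiran-2-yl]prop-2-enoate
Conditions: DDQ, CH2Cl2/pH 7 buffer (10:1), 0 °C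
Reagents that add atoms: none
Why: Oxidative cleavage of the electron-rich 4-methoxybenzyl ether by DDQ under buffered conditions spares the silyl ether, the oxirane and the enoate.

**Step 11**
Reactants: 15 primary alcohol
Product: 16 methyl (2E)-2-[(1S)-2-oxo-1-(triethylsilyloxy)ethyl]-3-[(2S,3R)-3-(prop-1-en-2-yl)oxiran-2-yl]prop-2-enoate
Conditions: Dess–Martin periodinane, NaHCO3, CH2Cl2, 0 °C; used at once
Reagents that add atoms: none
Why: Neutral Dess–Martin oxidation gives the α-silyloxy aldehyde (C8) without epimerisation at C9 when it is used immediately.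

**Step 12**
Reactants: 17 (2E)-but-2-enal; 18 vinylmagnesium bromide
Product: 19 rac-(4E)-hexa-1,4-dien-3-ol
Conditions: CH2=CHMgBr, THF, −78 → 0 °C; H2O
Reagents that add atoms: none
Why: 1,2-Addition of the Grignard reagent to the enal gives the racemic bis-allylic alcohol.

**Step 13**
Reactants: 19 rac-(4E)-hexa-1,4-dien-3-ol
Product: 20 (3S,4E)-hexa-1,4-dien-3-ol
Conditions: Ti(OiPr)4 (15 mol %), D-(−)-diisopropyl tartrate (18 mol %), t-BuOOH (0.6 equiv), 4 Å MS, CH2Cl2, −20 °C, to about 55–60 % conversion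
Reagents that add atoms: none
Why: Sharpless kinetic resolution: with D-(−)-tartrate the (R)-alcohol is epoxidised fast at its propenyl double bond, leaving the (S)-alcohol (future C6) in high ee.

**Step 14**
Reactants: 20 (3S,4E)-hexa-1,4-dien-3-ol; 21 2-(bromomethyl)prop-2-enoic acid
Product: 22 (3S,4E)-hexa-1,4-dien-3-yl 2-(bromomethyl)prop-2-enoate
Conditions: DCC, DMAP (5 mol %), CH2Cl2, 0 °C
Reagents that add atoms: none
Why: Steglich esterification does not break the carbinol C–O bond, so the configuration is retained.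

**Step 15**
Reactants: 22 (3S,4E)-hexa-1,4-dien-3-yl 2-(bromomethyl)prop-2-enoate
Product: 23 (5R)-3-(bromomethyl)-5-[(1E)-prop-1-en-1-yl]furan-2(5H)-one
Conditions: second-generation Grubbs catalyst (5 mol %), toluene, 70 °C, 0.01 M
Reagents that add atoms: none
Why: Ring-closing metathesis: the catalyst loads on the terminal vinyl group and closes onto the acrylate to give the butenolide with loss of ethene, the internal propenyl group and the allylic bromide being spectators (the descriptor becomes R by priority only).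

**Step 16**
Reactants: 24 (2E)-2-methylbut-2-en-1-ol
Product: 25 [(2R,3R)-2,3-dimethyloxiran-2-yl]methanol
Conditions: Ti(OiPr)4 (10 mol %), D-(−)-diisopropyl tartrate (12 mol %), t-BuOOH, 4 Å MS, CH2Cl2, −20 °C
Reagents that add atoms: tert-butyl hydroperoxide CC(C)(C)OO
Why: Sharpless asymmetric epoxidation of the E-trisubstituted allylic alcohol with D-(−)-tartrate gives the (2R,3R) epoxy alcohol; the stereospecific syn oxygen transfer keeps the two methyl groups cis.

**Step 17**
Reactants: 25 [(2R,3R)-2,3-dimethyloxiran-2-yl]methanol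
Product: 26 (2S,3R)-2,3-dimethyloxirane-2-carboxylic acid
Conditions: RuCl3·xH2O (2 mol %), NaIO4, MeCN/EtOAc/H2O, 20 °C
Reagents that add atoms: water O
Why: Catalytic RuO4 oxidation (Sharpless conditions) takes the primary alcohol to the glycidic acid without touching the oxirane (the C2 descriptor changes to S by priority only).

**Step 18**
Reactants: 23 (5R)-3-(bromomethyl)-5-[(1E)-prop-1-en-1-yl]furan-2(5H)-one; 16 aldehyde
Product: 28 methyl (2E)-2-{(1S,2R)-2-hydroxy-2-[(2R,3R)-4-methylidene-5-oxo-2-[(1E)-prop-1-en-1-yl]oxolan-3-yl]-1-(triethylsilyloxy)ethyl}-3-[(2S,3R)-3-(prop-1-en-2-yl)oxiran-2-yl]prop-2-enoate, via allylzinc bromide 27 (not isolated)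
Conditions: Zn dust (activated), THF/sat. aq NH4Cl (3:1), 0 → 20 °C, 23 in 1.5-fold excess
Reagents that add atoms: zinc [Zn] (held only in 27)
Why: Barbier allylation: the allylzinc attacks through the ring γ-carbon (SE2′) in a closed chair transition state on the face trans to the propenyl group (sets C7, trans lactone) with the aldehyde chain equatorial, which is also the Felkin–Anh face of the α-silyloxy aldehyde, so reagent and substrate control are matched and deliver the (8R) carbinol, the C8 epimer of the target.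

**Step 19**
Reactants: 28 (8R)-alcohol; 26 (2S,3R)-2,3-dimethyloxirane-2-carboxylic acid
Product: 29 methyl (2E)-2-{(1S,2S)-2-{[(2S,3R)-2,3-dimethyloxiran-2-yl]carbonyloxy}-2-[(2R,3S)-4-methylidene-5-oxo-2-[(1E)-prop-1-en-1-yl]oxolan-3-yl]-1-(triethylsilyloxy)ethyl}-3-[(2S,3R)-3-(prop-1-en-2-yl)oxiran-2-yl]prop-2-enoate
Conditions: PPh3, DIAD (betaine pre-formed), toluene, 0 → 20 °C
Reagents that add atoms: none
Why: Mitsunobu esterification: SN2 displacement of the oxyphosphonium by the carboxylate of 26 inverts C8 from R to the required S and installs the side chain in the same operation.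

**Step 20**
Reactants: 29 seco-diene
Product: 30 9-O-triethylsilyl ether of the target (ten-membered ring closed; all configurations as in 31)
Conditions: second-generation Hoveyda–Grubbs catalyst (15 mol %, in portions), toluene, 60 °C, 1 mM
Reagents that add atoms: none
Why: Ring-closing metathesis between the propenyl and isopropenyl groups (propene lost): the trans lactone, the cis oxirane and the 1(10) enoate pre-organise the chain, and the ten-membered ring strongly favours the ring-cis (4Z) trisubstituted alkene.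

**Step 21**
Reactants: 30 silyl ether
Product: 31 target (CNP0291485.6)
Conditions: HF·pyridine, pyridine, THF, 0 °C
Reagents that add atoms: none
Why: Buffered fluoride cleavage of the secondary triethylsilyl ether frees the C9 hydroxyl without acyl migration or opening of either oxirane; no stereocentre is touched.

**Compound list**
1 | 2-methylbut-1-en-3-yne | C=C(C)C#C | starting material
2 | lithium 3-methylbut-3-en-1-yn-1-ide (lithium acetylide of 1) | [Li]C#CC(C)=C | intermediate
3 | 4-methylpent-4-en-2-yn-1-ol | C=C(C)C#CCO | intermediate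
4 | (2Z)-4-methylpenta-2,4-dien-1-ol | C=C(C)/C=C\CO | intermediate
5 | [(2S,3R)-3-(prop-1-en-2-yl)oxiran-2-yl]methanol (cis-epoxide) | C=C(C)[C@H]1O[C@H]1CO | intermediate
6 | (2R,3R)-3-(prop-1-en-2-yl)oxirane-2-carbaldehyde (cis-epoxide) | C=C(C)[C@H]1O[C@H]1C=O | intermediate
7 | (R)-glycidol, [(2R)-oxiran-2-yl]methanol | OC[C@@H]1CO1 | starting material
8 | (2S)-2-{[(4-methoxyphenyl)methoxy]methyl}oxirane | COc1ccc(COC[C@@H]2CO2)cc1 | intermediate
9 | methyl (3S)-3-hydroxy-4-[(4-methoxyphenyl)methoxy]butanoate | COC(=O)C[C@H](O)COCc1ccc(OC)cc1 | intermediate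
10 | methyl (3S)-4-[(4-methoxyphenyl)methoxy]-3-(triethylsilyloxy)butanoate | COC(=O)C[C@H](O[Si](CC)(CC)CC)COCc1ccc(OC)cc1 | intermediate
11 | lithium enolate of 10, lithium (3S)-1-methoxy-4-[(4-methoxyphenyl)methoxy]-3-(triethylsilyloxy)but-1-en-1-olate | COC(O[Li])=C[C@H](O[Si](CC)(CC)CC)COCc1ccc(OC)cc1 | intermediate
12 | methyl (3S)-2-{hydroxy[(2S,3R)-3-(prop-1-en-2-yl)oxiran-2-yl]methyl}-4-[(4-methoxyphenyl)methoxy]-3-(triethylsilyloxy)butanoate (mixture at C2 and the new carbinol carbon) | C=C(C)[C@H]1O[C@H]1C(O)C(C(=O)OC)[C@H](O[Si](CC)(CC)CC)COCc2ccc(OC)cc2 | intermediate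
13 | methanesulfonate of 12 (OH replaced by OSO2Me, configurations unchanged) | C=C(C)[C@H]1O[C@H]1C(OS(C)(=O)=O)C(C(=O)OC)[C@H](O[Si](CC)(CC)CC)COCc2ccc(OC)cc2 | intermediate
14 | methyl (2E)-2-[(1S)-2-[(4-methoxyphenyl)methoxy]-1-(triethylsilyloxy)ethyl]-3-[(2S,3R)-3-(prop-1-en-2-yl)oxiran-2-yl]prop-2-enoate | C=C(C)[C@H]1O[C@H]1/C=C(/C(=O)OC)[C@H](O[Si](CC)(CC)CC)COCc2ccc(OC)cc2 | intermediate
15 | methyl (2E)-2-[(1S)-2-hydroxy-1-(triethylsilyloxy)ethyl]-3-[(2S,3R)-3-(prop-1-en-2-yl)oxiran-2-yl]prop-2-enoate | C=C(C)[C@H]1O[C@H]1/C=C(/C(=O)OC)[C@H](O[Si](CC)(CC)CC)CO | intermediate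
16 | methyl (2E)-2-[(1S)-2-oxo-1-(triethylsilyloxy)ethyl]-3-[(2S,3R)-3-(prop-1-en-2-yl)oxiran-2-yl]prop-2-enoate | C=C(C)[C@H]1O[C@H]1/C=C(/C(=O)OC)[C@H](O[Si](CC)(CC)CC)C=O | intermediate
17 | (2E)-but-2-enal (crotonaldehyde) | C/C=C/C=O | starting material
18 | vinylmagnesium bromide | C=C[Mg]Br | starting material
19 | rac-(4E)-hexa-1,4-dien-3-ol | C=CC(O)/C=C/C | intermediate
20 | (3S,4E)-hexa-1,4-dien-3-ol | C=C[C@H](O)/C=C/C | intermediate
21 | 2-(bromomethyl)prop-2-enoic acid | C=C(CBr)C(=O)O | starting material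
22 | (3S,4E)-hexa-1,4-dien-3-yl 2-(bromomethyl)prop-2-enoate | C=C(CBr)C(=O)O[C@H](/C=C/C)C=C | intermediate
23 | (5R)-3-(bromomethyl)-5-[(1E)-prop-1-en-1-yl]furan-2(5H)-one | O=C1O[C@H](/C=C/C)C=C1CBr | intermediate
24 | (2E)-2-methylbut-2-en-1-ol (tiglyl alcohol) | C/C=C(\C)CO | starting material
25 | [(2R,3R)-2,3-dimethyloxiran-2-yl]methanol (methyl groups cis) | OC[C@@]1(C)O[C@@H]1C | intermediate
26 | (2S,3R)-2,3-dimethyloxirane-2-carboxylic acid (methyl groups cis) | OC(=O)[C@@]1(C)O[C@@H]1C | intermediate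
27 | bromo{[(5R)-2-oxo-5-[(1E)-prop-1-en-1-yl]-2,5-dihydrofuran-3-yl]methyl}zinc | Br[Zn]CC1=C[C@@H](/C=C/C)OC1=O | intermediate
28 | methyl (2E)-2-{(1S,2R)-2-hydroxy-2-[(2R,3R)-4-methylidene-5-oxo-2-[(1E)-prop-1-en-1-yl]oxolan-3-yl]-1-(triethylsilyloxy)ethyl}-3-[(2S,3R)-3-(prop-1-en-2-yl)oxiran-2-yl]prop-2-enoate (trans lactone, 8R, 9S) | C=C1C(=O)O[C@H](/C=C/C)[C@H]1[C@@H](O)[C@@H](O[Si](CC)(CC)CC)/C(C(=O)OC)=C\[C@@H]2O[C@@H]2C(C)=C | intermediate
29 | methyl (2E)-2-{(1S,2S)-2-{[(2S,3R)-2,3-dimethyloxiran-2-yl]carbonyloxy}-2-[(2R,3S)-4-methylidene-5-oxo-2-[(1E)-prop-1-en-1-yl]oxolan-3-yl]-1-(triethylsilyloxy)ethyl}-3-[(2S,3R)-3-(prop-1-en-2-yl)oxiran-2-yl]prop-2-enoate (8S, 9S) | C=C1C(=O)O[C@H](/C=C/C)[C@H]1[C@H](OC(=O)[C@@]2(C)O[C@@H]2C)[C@@H](O[Si](CC)(CC)CC)/C(C(=O)OC)=C\[C@@H]3O[C@@H]3C(C)=C | intermediate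
30 | 9-O-triethylsilyl ether of the target: (1(10)E,4Z)-germacradienolide ring with 2S,3R,6R,7S,8S,9S and the (2S,3R)-epoxy ester at O8 | C=C1C(=O)O[C@@H]2/C=C(/C)[C@H]3O[C@H]3/C=C(/C(=O)OC)[C@H](O[Si](CC)(CC)CC)[C@@H](OC(=O)[C@@]3(C)O[C@@H]3C)[C@@H]12 | intermediate
31 | methyl (1(10)E,4Z,2S,3R,6R,7S,8S,9S)-8-{[(2S,3R)-2,3-dimethyloxiran-2-yl]carbonyloxy}-2,3-epoxy-9-hydroxy-12-oxogermacra-1(10),4,11(13)-trien-12,6-olid-14-oate (CNP0291485.6) | C=C1C(=O)O[C@@H]2/C=C(/C)[C@H]3O[C@H]3/C=C(/C(=O)OC)[C@H](O)[C@@H](OC(=O)[C@@]3(C)O[C@@H]3C)[C@@H]12 | target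

**Totals**
Total step count: 21. Longest linear sequence: 12 (steps 1–4, 8–11, 18–21).

**Steps most likely to fail**

Step 20 (ring-closing metathesis to a strained ten-membered ring from a hindered isopropenyl oxirane and an internal propenyl group). Fallback: change the order of ring closure and acylation. It sets out from 28: ring-closing metathesis on the free alcohol (second-generation Hoveyda–Grubbs catalyst, toluene, 60 °C, 1 mM), which has a small C8 substituent of opposite configuration and so a different set of reactive conformers, would give the macrocyclic (8R)-alcohol F1. Mitsunobu esterification of F1 with 26 (PPh3, DIAD, toluene) then inverts C8 on the ring and comes back to the route at 30.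

Step 19 (Mitsunobu inversion at a carbinol flanked by two branched carbons; elimination toward the methylene lactone can compete). Fallback: invert by oxidation and reduction, then acylate with retention. It sets out from 28: Dess–Martin periodinane gives the C8 ketone F2. Luche reduction (NaBH4, CeCl3·7H2O, MeOH, −78 °C), with Felkin–Anh attack anti to the C9 silyloxy group, would give the (8S)-alcohol F3. Steglich esterification of F3 with 26 (DCC, DMAP, CH2Cl2, 0 °C) comes back at 29.

Step 18 (zinc Barbier coupling: possible reductive opening of the epoxy enoate, enolisation of 16, incomplete diastereocontrol). Fallback: replace the metal-mediated Barbier by a thermal allylboration with an isolated reagent. It sets out from 23: borylation (B2pin2, Pd2(dba)3 cat., toluene, 50 °C) gives the pinacol allylboronate F4. Heating F4 with 16 (toluene, 50 °C, no reducing metal and no Lewis acid) passes through the same closed chair transition state to the pinacol borate ester F5, which is hydrolysed on aqueous work-up and comes back at 28.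

**Further compounds**
F1 | step 20 | macrocyclic (8R)-alcohol: the ten-membered ring of 30 with a free 8-hydroxyl of inverted configuration in place of the ester (9-O-triethylsilyl) | C=C1C(=O)O[C@@H]2/C=C(/C)[C@H]3O[C@H]3/C=C(/C(=O)OC)[C@H](O[Si](CC)(CC)CC)[C@H](O)[C@@H]12
F2 | step 19 | C8 ketone of 28, methyl (2E)-2-{(1S)-2-oxo-2-[(2R,3S)-4-methylidene-5-oxo-2-[(1E)-prop-1-en-1-yl]oxolan-3-yl]-1-(triethylsilyloxy)ethyl}-3-[(2S,3R)-3-(prop-1-en-2-yl)oxiran-2-yl]prop-2-enoate | C=C1C(=O)O[C@H](/C=C/C)[C@H]1C(=O)[C@@H](O[Si](CC)(CC)CC)/C(C(=O)OC)=C\[C@@H]2O[C@@H]2C(C)=C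
F3 | step 19 | (8S)-alcohol, the C8 epimer of 28 | C=C1C(=O)O[C@H](/C=C/C)[C@H]1[C@H](O)[C@@H](O[Si](CC)(CC)CC)/C(C(=O)OC)=C\[C@@H]2O[C@@H]2C(C)=C
F4 | step 18 | (5R)-5-[(1E)-prop-1-en-1-yl]-3-[(4,4,5,5-tetramethyl-1,3,2-dioxaborolan-2-yl)methyl]furan-2(5H)-one | CC1(C)OB(CC2=C[C@@H](/C=C/C)OC2=O)OC1(C)C
F5 | step 18 | pinacol borate ester of 28 (O8–B bond, configurations as in 28) | C=C1C(=O)O[C@H](/C=C/C)[C@H]1[C@@H](OB2OC(C)(C)C(C)(C)O2)[C@@H](O[Si](CC)(CC)CC)/C(C(=O)OC)=C\[C@@H]3O[C@@H]3C(C)=C
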